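**Retrosynthetic overview**
- Target ⇐ hydrogenolysis of its bis-O-benzyl ether ⇐ Friedel–Crafts C-arylation of a 5-aryl-3,4-bis(benzyloxymethyl)oxolan-2-ol (lactol) with 2,6-dimethoxyphenol, which installs the syringyl ring trans to C3.
- Lactol ⇐ DIBAL ⇐ all-trans γ-lactone ⇐ anti alkylation (BOMCl) of a 4,5-trans γ-aryl lactone ⇐ ArMgBr addition/lactonisation of an aldehyde-ester.
- Aldehyde-ester ⇐ ozonolysis of ethyl (R,E)-3-(benzyloxymethyl)hex-4-enoate ⇐ Johnson–Claisen [3,3] rearrangement of (R,E)-5-benzyloxypent-3-en-2-ol. This is the key step: it makes the C3–C4 (lignan 8–8′) bond with 1,3-chirality transfer.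
- Allylic alcohol ⇐ Red-Al reduction ⇐ C-alkylation of (R)-but-3-yn-2-ol, the only purchased stereocentre. It relays to C4, which then controls C3, C5 and C2.
- Ring order: the single oxolane ring is closed once, as the γ-lactone (step 5), then carried through lactol to the 2,5-diaryl-THF.

Assumption: (R)-but-3-yn-2-ol is taken as an inexpensive commercial enantiopure building block (both enantiomers are sold).

**Route**

Step 1
Reactants: 1, (R)-but-3-yn-2-ol; 2, benzyl chloromethyl ether (BOMCl)
Product: 3, (2R)-5-(benzyloxy)pent-3-yn-2-ol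
Conditions: EtMgBr (2.1 equiv), THF, 0 °C → rt; then 2, 0 °C → rt
Reagents that add atoms: benzyl chloromethyl ether, ClCOCc1ccccc1
Why: The alkynyl Grignard of the O,C-dimetallated alkynol is far more nucleophilic than the magnesium alkoxide and is alkylated at carbon by the α-chloro ether (acetylide alkylation), leaving the carbinol centre untouched.

Step 2
Reactants: 3, (2R)-5-(benzyloxy)pent-3-yn-2-ol
Product: 4, (2R,3E)-5-(benzyloxy)pent-3-en-2-ol
Conditions: Red-Al, THF, 0 °C → rt
Reagents that add atoms: none
Why: Alkoxide-directed trans-hydroalumination of the propargylic alcohol gives only the E-allylic alcohol, and the stereocentre is not involved.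

Step 3
Reactants: 4, (2R,3E)-5-(benzyloxy)pent-3-en-2-ol; 5, triethyl orthoacetate
Product: 6, ethyl (3R,4E)-3-[(benzyloxy)methyl]hex-4-enoate
Conditions: MeC(OEt)3 (excess), EtCO2H (cat.), 138 °C, –EtOH
Reagents that add atoms: triethyl orthoacetate, CCOC(C)(OCC)OCC
Why: Johnson–Claisen [3,3]-sigmatropic rearrangement through a chair transition state with the carbinol methyl equatorial transfers the C–O chirality suprafacially across the E-alkene, forming the future C3–C4 bond and the (R)-configured centre together with an E-propenyl group.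

Step 4
Reactants: 6, ethyl (3R,4E)-3-[(benzyloxy)methyl]hex-4-enoate
Product: 7, ethyl (3S)-3-[(benzyloxy)methyl]-4-oxobutanoate
Conditions: O3, CH2Cl2, –78 °C (indicator end-point); PPh3, –78 °C → rt; used crude
Reagents that add atoms: ozone, [O-][O+]=O
Why: Ozonolysis with neutral reductive work-up cleaves the propenyl group to the aldehyde without touching the α-stereocentre (same spatial arrangement; the descriptor changes only by CIP priority).

Step 5
Reactants: 7, ethyl (3S)-3-[(benzyloxy)methyl]-4-oxobutanoate; 8, (3,4,5-trimethoxyphenyl)magnesium bromide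
Product: 9, (4S,5R)-4-[(benzyloxy)methyl]-5-(3,4,5-trimethoxyphenyl)oxolan-2-one (4,5-trans; the 4S,5S epimer is removed by chromatography)
Conditions: 8 (1.1 equiv), THF, –78 °C; aq. NH4Cl; then p-TsOH (cat.), CH2Cl2, rt
Reagents that add atoms: (3,4,5-trimethoxyphenyl)magnesium bromide, COc1cc([Mg]Br)cc(OC)c1OC
Why: Chemoselective Grignard addition to the aldehyde followed by γ-lactonisation closes the future THF ring; C5 forms under Felkin-type 1,2-induction from C4 with only modest preference, so the 4,5-trans lactone is isolated by chromatography.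

Step 6
Reactants: 9, (4S,5R)-lactone; 2, benzyl chloromethyl ether
Product: 10, (3S,4S,5R)-3,4-bis[(benzyloxy)methyl]-5-(3,4,5-trimethoxyphenyl)oxolan-2-one
Conditions: LDA (1.1 equiv), THF, –78 °C; then 2, –78 → –40 °C
Reagents that add atoms: benzyl chloromethyl ether, ClCOCc1ccccc1
Why: Lactone enolate alkylation occurs on the face anti to the adjacent C4 substituent, giving the 3,4-trans (3S) product under substrate control.

Step 7
Reactants: 10, (3S,4S,5R)-lactone
Product: 11, (3S,4S,5R)-3,4-bis[(benzyloxy)methyl]-5-(3,4,5-trimethoxyphenyl)oxolan-2-ol (anomer mixture)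
Conditions: DIBAL-H (1.1 equiv), CH2Cl2, –78 °C
Reagents that add atoms: none
Why: Low-temperature DIBAL half-reduction of a γ-lactone stops at the lactol, the oxocarbenium precursor, and no stereocentre is affected.

Step 8
Reactants: 11, lactol; 12, 2,6-dimethoxyphenol
Product: 13, 4-[(2R,3S,4S,5R)-3,4-bis[(benzyloxy)methyl]-5-(3,4,5-trimethoxyphenyl)oxolan-2-yl]-2,6-dimethoxyphenol
Conditions: 12 (1.5 equiv), BF3·OEt2 (1.2 equiv), CH2Cl2, –78 → –20 °C
Reagents that add atoms: 2,6-dimethoxyphenol, COc1cccc(OC)c1O
Why: BF3 generates the cyclic oxocarbenium ion, which undergoes Friedel–Crafts C-arylation at the position para to the phenol OH, anti to the C3 substituent; because the new p-hydroxybenzylic C–O bond can re-ionise, the 2,3-trans (2R, all-trans) isomer is also the thermodynamic product.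

Step 9
Reactants: 13, bis-benzyl ether
Product: 14, 4-[(2R,3S,4S,5R)-3,4-bis(hydroxymethyl)-5-(3,4,5-trimethoxyphenyl)oxolan-2-yl]-2,6-dimethoxyphenol (target, CID 56680032)
Conditions: H2 (1 atm), Pd(OH)2/C, EtOAc–MeOH, rt, stopped at full debenzylation
Reagents that add atoms: none
Why: Hydrogenolysis removes the two primary benzyl ethers, which should cleave faster than the hindered cyclic benzylic C–O bonds of the 2,5-diaryl-THF, and no stereocentre is touched.

**Compound list**
1 | (R)-but-3-yn-2-ol | C[C@@H](O)C#C | starting material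
2 | benzyl chloromethyl ether | ClCOCc1ccccc1 | starting material
3 | (2R)-5-(benzyloxy)pent-3-yn-2-ol | C[C@@H](O)C#CCOCc1ccccc1 | intermediate
4 | (2R,3E)-5-(benzyloxy)pent-3-en-2-ol | C[C@@H](O)/C=C/COCc1ccccc1 | intermediate
5 | triethyl orthoacetate | CCOC(C)(OCC)OCC | starting material
6 | ethyl (3R,4E)-3-[(benzyloxy)methyl]hex-4-enoate | CCOC(=O)C[C@@H](COCc1ccccc1)/C=C/C | intermediate
7 | ethyl (3S)-3-[(benzyloxy)methyl]-4-oxobutanoate | CCOC(=O)C[C@@H](COCc1ccccc1)C=O | intermediate
8 | (3,4,5-trimethoxyphenyl)magnesium bromide | COc1cc([Mg]Br)cc(OC)c1OC | starting material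
9 | (4S,5R)-4-[(benzyloxy)methyl]-5-(3,4,5-trimethoxyphenyl)oxolan-2-one | O=C1C[C@@H](COCc2ccccc2)[C@H](c3cc(OC)c(OC)c(OC)c3)O1 | intermediate
10 | (3S,4S,5R)-3,4-bis[(benzyloxy)methyl]-5-(3,4,5-trimethoxyphenyl)oxolan-2-one | O=C1[C@H](COCc2ccccc2)[C@@H](COCc3ccccc3)[C@H](c4cc(OC)c(OC)c(OC)c4)O1 | intermediate
11 | (3S,4S,5R)-3,4-bis[(benzyloxy)methyl]-5-(3,4,5-trimethoxyphenyl)oxolan-2-ol | OC1[C@H](COCc2ccccc2)[C@@H](COCc3ccccc3)[C@H](c4cc(OC)c(OC)c(OC)c4)O1 | intermediate
12 | 2,6-dimethoxyphenol | COc1cccc(OC)c1O | starting material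
13 | 4-[(2R,3S,4S,5R)-3,4-bis[(benzyloxy)methyl]-5-(3,4,5-trimethoxyphenyl)oxolan-2-yl]-2,6-dimethoxyphenol | COc1cc([C@@H]2O[C@@H](c3cc(OC)c(OC)c(OC)c3)[C@H](COCc4ccccc4)[C@H]2COCc5ccccc5)cc(OC)c1O | intermediate
14 | 4-[(2R,3S,4S,5R)-3,4-bis(hydroxymethyl)-5-(3,4,5-trimethoxyphenyl)oxolan-2-yl]-2,6-dimethoxyphenol | COc1cc([C@@H]2O[C@@H](c3cc(OC)c(OC)c(OC)c3)[C@H](CO)[C@H]2CO)cc(OC)c1O | target

**Totals**
Total step count: 9. Longest linear sequence: 9 (fully linear from 1).

**Three steps most likely to fail**
1. Step 5: diastereoselectivity at the benzylic C5 is poor, and the α-formyl centre of 7 can epimerise. Fallback: add the aryl group under chelation control (MgBr2·OEt2, CH2Cl2) to get the opposite (cis-lactone) adduct selectively, saponify, and close the lactone by Mitsunobu reaction with inversion at the benzylic carbon to reach 9.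
2. Step 8: the Friedel–Crafts arylation may give O-arylation, over-arylation through the ring-opened quinone methide, or the wrong ring position. Fallback: reverse the polarity by adding (4-benzyloxy-3,5-dimethoxyphenyl)lithium to lactone 10 and reducing the hemiketal with Et3SiH/BF3·OEt2, with BF3-mediated equilibration to the 2,3-trans isomer if needed; the extra benzyl group is removed in step 9.
3. Step 9: the benzylic C–O bonds of the 2,5-diaryl-THF may be hydrogenolysed competitively. Fallback: change the protecting-group plan by introducing both hydroxymethyl groups with formaldehyde (steps 1 and 6) and carrying them as TBDPS ethers, finishing with TBAF instead of hydrogen.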